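**Plan**
- Locants used throughout: decalin numbered like a clerodane (ring A = C1–C5, C10; ring B = C5–C10); C3 bears the isopropylidene, C4 the propanoic acid chain, C5/C8/C9 the methyls, C9 the arylmethyl group; β = face of the C5 methyl.
- Retrosynthesis: first cut the aryl O–H (as OMe), C3=CMe2 (C3 ketone + acetone), C8–CH3 (cuprate), a helper oxygen at C6 and C9–CH2Ar (enolate benzylation), giving a trans-decalin-6,8-dione. Then cut C5–C10 and C7–C8 together (Michael addition/Claisen condensation) to an acyclic keto enoate, itself opened from a Diels–Alder cyclohexene.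
- Forward order: cyclohexene (latent methyl ketone and acid chain) → acyclic keto enoate with the C4 stereocentre → ring A and ring B closed in one operation → ring-B editing (C9 benzyl, C8 methyl, C6 deoxygenation) → C3 isopropylidene → hydroquinone.
- Enabling feature: C6, the ring-B methylene between quaternary C5 and C7, can be a ketone whose two α-carbons C5 and C7 act as nucleophiles in turn; C10 and C8 are the β-carbon and carboxyl carbon of one (E)-2-methyl enoate (α-carbon C9); C1–C4 of ring A is the tether. The resulting C6/C8 dione then steers C9 and C8.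
- Stereochemistry: C4 from the auxiliary-controlled Diels–Alder reaction; C5 and C10 from C4 through the chair transition state of the ring-A closure; C9 by benzylation anti to the C5 methyl; C8 by axial cuprate addition.

Key step: step 12

Assumption: commercial 3-methylpenta-1,3-diene is an E/Z mixture; only the (E)-isomer can readily reach the s-cis conformation and is taken to react in step 6, so the diene is used in excess.

**Route**

Step 1
Reactants: 1 4-methoxy-2-methylphenol
Product: 2 2-hydroxy-5-methoxy-3-methylbenzaldehyde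
Conditions: (CH2O)n, MgCl2, Et3N, MeCN, reflux
Reagents that add atoms: paraformaldehyde (formaldehyde unit), C=O
Why: Magnesium-mediated ortho-formylation of the phenoxide (hydroxymethylation, then hydride transfer to a second formaldehyde) should occur at C-6, the only free position ortho to the hydroxyl group.

Step 2
Reactants: 2 2-hydroxy-5-methoxy-3-methylbenzaldehyde
Product: 3 2,5-dimethoxy-3-methylbenzaldehyde
Conditions: MeI, K2CO3, DMF, 20 °C
Reagents that add atoms: iodomethane, CI
Why: Williamson O-methylation of the phenoxide should be clean and gives the hydroquinone as its base-stable dimethyl ether.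

Step 3
Reactants: 3 2,5-dimethoxy-3-methylbenzaldehyde
Product: 4 (2,5-dimethoxy-3-methylphenyl)methanol
Conditions: NaBH4, MeOH, 0 °C
Reagents that add atoms: none
Why: Borohydride reduction of the aryl aldehyde to the benzylic alcohol is routine.

Step 4
Reactants: 4 (2,5-dimethoxy-3-methylphenyl)methanol
Product: 5 1-(bromomethyl)-2,5-dimethoxy-3-methylbenzene
Conditions: PBr3, Et2O, 0 °C
Reagents that add atoms: phosphorus tribromide, BrP(Br)Br
Why: Bromination through the phosphite ester (SN2 by bromide) should give the electron-rich benzylic bromide needed in step 13.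

Step 5
Reactants: 6 (4R)-4-benzyl-1,3-oxazolidin-2-one
Product: 7 (4R)-3-acryloyl-4-benzyl-1,3-oxazolidin-2-one
Conditions: n-BuLi, THF, −78 °C; then CH2=CHCOCl, −78 → 0 °C
Reagents that add atoms: acryloyl chloride, C=CC(Cl)=O
Why: N-Acylation of the lithiated oxazolidinone gives the chelating dienophile that carries the only external source of chirality.

Step 6
Reactants: 7 (4R)-3-acryloyl-4-benzyl-1,3-oxazolidin-2-one; 8 (3E)-3-methylpenta-1,3-diene
Product: 9 (4R)-4-benzyl-3-{[(1S,2S)-2,3-dimethylcyclohex-3-en-1-yl]carbonyl}-1,3-oxazolidin-2-one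
Conditions: Et2AlCl, CH2Cl2, −78 °C
Reagents that add atoms: none
Why: In this Lewis acid-promoted Diels–Alder reaction of the aluminium-chelated s-cis acrylimide the diene should add to the face opposite the benzyl group, setting ring C-1 as S (the future decalin C-4), while the terminal methyl of the diene directs the 1,2 orientation and the endo mode gives the cis 2-methyl group, whose configuration is erased later.

Step 7
Reactants: 9 (4R)-4-benzyl-3-{[(1S,2S)-2,3-dimethylcyclohex-3-en-1-yl]carbonyl}-1,3-oxazolidin-2-one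
Product: 10 (1S,2S)-N-methoxy-N,2,3-trimethylcyclohex-3-ene-1-carboxamide
Conditions: MeNH(OMe)·HCl, AlMe3, CH2Cl2, 0 → 20 °C
Reagents that add atoms: N,O-dimethylhydroxylamine hydrochloride, CNOC.Cl
Why: Aluminium amide aminolysis of the imide should release the auxiliary and give the N-methoxy-N-methylamide without touching the α-stereocentre.

Step 8
Reactants: 10 (1S,2S)-N-methoxy-N,2,3-trimethylcyclohex-3-ene-1-carboxamide
Product: 11 1-[(1S,2S)-2,3-dimethylcyclohex-3-en-1-yl]pent-4-en-1-one
Conditions: CH2=CHCH2CH2MgBr, THF, 0 °C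
Reagents that add atoms: but-3-en-1-ylmagnesium bromide, C=CCC[Mg]Br
Why: Grignard acyl substitution through the stable chelated tetrahedral intermediate should stop at the ketone and brings in C-1, C-2 and C-10.

Step 9
Reactants: 11 1-[(1S,2S)-2,3-dimethylcyclohex-3-en-1-yl]pent-4-en-1-one
Product: 12 2-(but-3-en-1-yl)-2-[(1S,2S)-2,3-dimethylcyclohex-3-en-1-yl]-1,3-dioxolane
Conditions: Me3SiOCH2CH2OSiMe3, Me3SiOTf (cat.), CH2Cl2, −78 → −20 °C
Reagents that add atoms: 1,2-bis(trimethylsilyloxy)ethane, C[Si](C)(C)OCCO[Si](C)(C)C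
Why: Silyl-transfer ketalisation under aprotic, kinetically controlled conditions should mask the future C-3 ketone without enolisation, so the adjacent stereocentre is kept and loses its acidity for the base steps to come.

Step 10
Reactants: 12 2-(but-3-en-1-yl)-2-[(1S,2S)-2,3-dimethylcyclohex-3-en-1-yl]-1,3-dioxolane
Product: 13 methyl (2E)-5-{2-[(1S,2S)-2,3-dimethylcyclohex-3-en-1-yl]-1,3-dioxolan-2-yl}-2-methylpent-2-enoate
Conditions: methyl methacrylate (excess), second-generation Grubbs catalyst (5 mol %), CH2Cl2, 40 °C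
Reagents that add atoms: methyl methacrylate, C=C(C)C(=O)OC
Why: Olefin cross-metathesis of the monosubstituted alkene with the methacrylate should give the (E)-trisubstituted enoate (C-8 to C-10), the trisubstituted ring alkene being inert.

Step 11
Reactants: 13 methyl (2E)-5-{2-[(1S,2S)-2,3-dimethylcyclohex-3-en-1-yl]-1,3-dioxolan-2-yl}-2-methylpent-2-enoate
Product: 15 methyl (2E,7S,8S)-7-[2-(1,3-dioxolan-2-yl)ethyl]-6,6-(ethylenedioxy)-2,8-dimethyl-9-oxodec-2-enoate, via keto aldehyde 14 (not isolated)
Conditions: O3, CH2Cl2, −78 °C; Me2S; then (CH2OH)2, pyridinium p-toluenesulfonate (cat.), MgSO4, 20 °C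
Reagents that add atoms: ozone, [O-][O+]=O; ethane-1,2-diol, OCCO
Why: Ozonolysis should cleave only the electron-rich ring alkene (the enoate is deactivated), unmasking the methyl ketone (C-6, C-7) and the side-chain aldehyde, and the far more reactive aldehyde is then selectively acetalised while the ketone stays free.

Step 12
Reactants: 15 methyl (2E,7S,8S)-7-[2-(1,3-dioxolan-2-yl)ethyl]-6,6-(ethylenedioxy)-2,8-dimethyl-9-oxodec-2-enoate
Product: 17 trans-fused 3,3-(ethylenedioxy)-4β-[2-(1,3-dioxolan-2-yl)ethyl]-5β,9α-dimethyl-10α-H-decalin-6,8-dione (plan locants), via Michael adduct 16 (not isolated)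
Conditions: t-BuOK (3 equiv), t-BuOH–THF (1:5), 0 → 40 °C; then aq. NaH2PO4
Reagents that add atoms: none
Why: The alkoxide equilibrates the ketone enolates of 15; the more substituted C-5 enolate adds to the enoate in a 6-(enolexo)-exo-trig Michael closure of ring A (C5–C10), and the methyl ketone enolate (C-7) then attacks the ester carbonyl C-8 in a 6-(enolendo)-exo-trig Claisen (Dieckmann-type) closure of ring B, the sequence being pulled forward by irreversible deprotonation of the 1,3-dione. The closest known reaction type is the consecutive Michael–Claisen synthesis of cyclohexane-1,3-diones from methyl ketones and α,β-unsaturated esters (3-methylbutan-2-one and an acrylate give 4,4-dimethylcyclohexane-1,3-dione), run here within one chain. C-5 is controlled by the resident C-4 centre: in the chair transition state 1,3-allylic strain should keep H-4 near the enolate plane, the side chain equatorial and the enolate carbon C-6 equatorial, so the C-5 methyl becomes axial and cis to the side chain. C-10 is controlled by the (E)-enoate taking the equatorial site of the same chair, which should leave H-10 axial and trans to the C-5 methyl, and the two equatorial arms then close to the trans-decalin. C-9 is formed as an epimerisable centre (equatorial methyl expected) and is erased in step 13. The step needs regioselection between the C-5 and C-7 enolates, secured by ring size (C-7 attack on C-10 would give an eight-membered ring), and an intact C-4 centre, secured by the C-3 ketal, which removes the acidity of H-4 and prevents 1,4-diketone aldol closure.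

Step 13
Reactants: 17 trans-fused 3,3-(ethylenedioxy)-4β-[2-(1,3-dioxolan-2-yl)ethyl]-5β,9α-dimethyl-10α-H-decalin-6,8-dione; 5 1-(bromomethyl)-2,5-dimethoxy-3-methylbenzene
Product: 18 9α-(2,5-dimethoxy-3-methylbenzyl)-3,3-(ethylenedioxy)-4β-[2-(1,3-dioxolan-2-yl)ethyl]-5β,9β-dimethyl-10α-H-decalin-6,8-dione
Conditions: LDA (2.5 equiv), THF–DMPU, −78 → 0 °C; then 5, −78 → 0 °C
Reagents that add atoms: none
Why: In this γ-alkylation of the 1,3-diketone dianion C-9 carries the only γ-hydrogen (C-5 is quaternary), and the benzylic bromide should enter anti to the 1,3-related axial C-5 methyl, giving the quaternary centre with 9α-arylmethyl and 9β-methyl groups.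

Step 14
Reactants: 18 9α-(2,5-dimethoxy-3-methylbenzyl)-3,3-(ethylenedioxy)-4β-[2-(1,3-dioxolan-2-yl)ethyl]-5β,9β-dimethyl-10α-H-decalin-6,8-dione
Product: 19 the 8-(trifluoromethanesulfonyloxy)-7-en-6-one derived from 18 (enol triflate at the C-8 oxygen)
Conditions: Tf2O, pyridine, CH2Cl2, −78 → 0 °C
Reagents that add atoms: trifluoromethanesulfonic anhydride, O=S(=O)(OS(=O)(=O)C(F)(F)F)C(F)(F)F
Why: O-Sulfonylation of the dione enolate should take place at the C-8 oxygen, because the C-6 oxygen lies in the cleft between quaternary C-5 and the equatorial C-4 side chain (peri relationship), which gives the vinylogous triflate with the carbonyl kept at C-6.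

Step 15
Reactants: 19 the 8-(trifluoromethanesulfonyloxy)-7-en-6-one derived from 18
Product: 20 9α-(2,5-dimethoxy-3-methylbenzyl)-3,3-(ethylenedioxy)-4β-[2-(1,3-dioxolan-2-yl)ethyl]-5β,9β-dimethyl-10α-H-decal-7-en-6-one
Conditions: Pd(OAc)2 (5 mol %), PPh3, HCO2H, n-Bu3N, DMF, 60 °C
Reagents that add atoms: none
Why: Palladium-catalysed formate reduction of the enol triflate (oxidative addition to zerovalent palladium, decarboxylation of formate to a palladium hydride, reductive elimination) should replace the triflate by hydrogen and leave the enone with an unsubstituted β-carbon C-8.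

Step 16
Reactants: 20 9α-(2,5-dimethoxy-3-methylbenzyl)-3,3-(ethylenedioxy)-4β-[2-(1,3-dioxolan-2-yl)ethyl]-5β,9β-dimethyl-10α-H-decal-7-en-6-one
Product: 21 9α-(2,5-dimethoxy-3-methylbenzyl)-3,3-(ethylenedioxy)-4β-[2-(1,3-dioxolan-2-yl)ethyl]-5β,8α,9β-trimethyl-10α-H-decalin-6-one
Conditions: Me2CuLi (from CuBr·SMe2 and MeLi), Et2O, −40 → 0 °C; aq. NH4Cl
Reagents that add atoms: lithium dimethylcuprate, [Li+].C[Cu-]C
Why: Cuprate conjugate addition should be axial and anti to the pseudoaxial C-9 methyl and the C-5 methyl, that is from the α-face, which sets the axial 8α-methyl group that hydrogenation of a C-8 alkene would not give.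

Step 17
Reactants: 21 9α-(2,5-dimethoxy-3-methylbenzyl)-3,3-(ethylenedioxy)-4β-[2-(1,3-dioxolan-2-yl)ethyl]-5β,8α,9β-trimethyl-10α-H-decalin-6-one
Product: 22 9α-(2,5-dimethoxy-3-methylbenzyl)-3,3-(ethylenedioxy)-4β-[2-(1,3-dioxolan-2-yl)ethyl]-5β,8α,9β-trimethyl-10α-H-decalin
Conditions: N2H4·H2O, KOH, diethylene glycol, 130 °C then 200 °C
Reagents that add atoms: none
Why: Wolff–Kishner reduction (Huang-Minlon conditions) should remove the helper carbonyl at C-6 under basic conditions that leave both dioxolanes and the aryl methyl ethers intact.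

Step 18
Reactants: 22 9α-(2,5-dimethoxy-3-methylbenzyl)-3,3-(ethylenedioxy)-4β-[2-(1,3-dioxolan-2-yl)ethyl]-5β,8α,9β-trimethyl-10α-H-decalin
Product: 24 3-[9α-(2,5-dimethoxy-3-methylbenzyl)-5β,8α,9β-trimethyl-3-oxo-10α-H-decalin-4β-yl]propanoic acid, via keto aldehyde 23 (not isolated)
Conditions: 1 M HCl, THF, 20 °C; then NaClO2, NaH2PO4, 2-methylbut-2-ene, t-BuOH–H2O, 0 → 20 °C
Reagents that add atoms: water, O; sodium chlorite, [Na+].[O-]Cl=O
Why: Acid hydrolysis of both dioxolanes followed in the same flask by Pinnick oxidation of the liberated aldehyde should give the keto acid, the mild non-basic conditions being chosen so that the now enolisable C-4 centre is not epimerised.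

Step 19
Reactants: 24 3-[9α-(2,5-dimethoxy-3-methylbenzyl)-5β,8α,9β-trimethyl-3-oxo-10α-H-decalin-4β-yl]propanoic acid
Product: 25 3-[9α-(2,5-dimethoxy-3-methylbenzyl)-5β,8α,9β-trimethyl-3-(propan-2-ylidene)-10α-H-decalin-4β-yl]propanoic acid
Conditions: TiCl3(DME)1.5, Zn(Cu), DME, reflux; then 24 and acetone (6 equiv) added slowly, reflux
Reagents that add atoms: acetone, CC(C)=O
Why: McMurry mixed carbonyl coupling on low-valent titanium with excess acetone should convert the hindered C-3 ketone directly into the tetrasubstituted isopropylidene group, the acid being held as an unreactive titanium carboxylate.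

Step 20
Reactants: 25 3-[9α-(2,5-dimethoxy-3-methylbenzyl)-5β,8α,9β-trimethyl-3-(propan-2-ylidene)-10α-H-decalin-4β-yl]propanoic acid
Product: 27 3-[9α-(2,5-dihydroxy-3-methylbenzyl)-5β,8α,9β-trimethyl-3-(propan-2-ylidene)-10α-H-decalin-4β-yl]propanoic acid (CNP0286368.1), via quinone 26 (not isolated)
Conditions: (NH4)2Ce(NO3)6, MeCN–H2O, 0 °C; then Na2S2O4, H2O–EtOAc, 20 °C
Reagents that add atoms: water, O
Why: Oxidative demethylation of the 1,4-dimethoxyarene to the quinone and dithionite reduction during work-up should release the hydroquinone without strong acid that could isomerise the isopropylidene group.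

**Compound list**

1 | 4-methoxy-2-methylphenol | COc1ccc(O)c(C)c1 | starting material
2 | 2-hydroxy-5-methoxy-3-methylbenzaldehyde | COc1cc(C)c(O)c(C=O)c1 | intermediate
3 | 2,5-dimethoxy-3-methylbenzaldehyde | COc1cc(C)c(OC)c(C=O)c1 | intermediate
4 | (2,5-dimethoxy-3-methylphenyl)methanol | COc1cc(C)c(OC)c(CO)c1 | intermediate
5 | 1-(bromomethyl)-2,5-dimethoxy-3-methylbenzene | COc1cc(C)c(OC)c(CBr)c1 | intermediate
6 | (4R)-4-benzyl-1,3-oxazolidin-2-one | O=C1N[C@H](Cc2ccccc2)CO1 | starting material
7 | (4R)-3-acryloyl-4-benzyl-1,3-oxazolidin-2-one | C=CC(=O)N1[C@H](Cc2ccccc2)COC1=O | intermediate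
8 | (3E)-3-methylpenta-1,3-diene | C=C/C(C)=C/C | starting material
9 | (4R)-4-benzyl-3-{[(1S,2S)-2,3-dimethylcyclohex-3-en-1-yl]carbonyl}-1,3-oxazolidin-2-one | C[C@@H]1C(C)=CCC[C@@H]1C(=O)N1[C@H](Cc2ccccc2)COC1=O | intermediate
10 | (1S,2S)-N-methoxy-N,2,3-trimethylcyclohex-3-ene-1-carboxamide | C[C@@H]1C(C)=CCC[C@@H]1C(=O)N(C)OC | intermediate
11 | 1-[(1S,2S)-2,3-dimethylcyclohex-3-en-1-yl]pent-4-en-1-one | C[C@@H]1C(C)=CCC[C@@H]1C(=O)CCC=C | intermediate
12 | 2-(but-3-en-1-yl)-2-[(1S,2S)-2,3-dimethylcyclohex-3-en-1-yl]-1,3-dioxolane | C[C@@H]1C(C)=CCC[C@@H]1C1(CCC=C)OCCO1 | intermediate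
13 | methyl (2E)-5-{2-[(1S,2S)-2,3-dimethylcyclohex-3-en-1-yl]-1,3-dioxolan-2-yl}-2-methylpent-2-enoate | C[C@@H]1C(C)=CCC[C@@H]1C1(CC/C=C(\C)C(=O)OC)OCCO1 | intermediate
14 | methyl (2E,7S,8S)-6,6-(ethylenedioxy)-2,8-dimethyl-9-oxo-7-(3-oxopropyl)dec-2-enoate (keto aldehyde, not isolated) | CC(=O)[C@@H](C)[C@H](CCC=O)C1(CC/C=C(\C)C(=O)OC)OCCO1 | intermediate
15 | methyl (2E,7S,8S)-7-[2-(1,3-dioxolan-2-yl)ethyl]-6,6-(ethylenedioxy)-2,8-dimethyl-9-oxodec-2-enoate (C-8 epimerisable, erased in step 12) | CC(=O)[C@@H](C)[C@H](CCC1OCCO1)C1(CC/C=C(\C)C(=O)OC)OCCO1 | intermediate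
16 | ring-A keto ester (Michael adduct, not isolated): 5α-acetyl-5β-methyl-4β-[2-(1,3-dioxolan-2-yl)ethyl]-3,3-(ethylenedioxy)cyclohexane carrying CH(CH3)CO2CH3 at C-10 (10α-H), C-9 unassigned | C1COC2(O1)CC[C@H](C(C)C(=O)OC)[C@@](C)(C(C)=O)[C@@H]2CCC1OCCO1 | intermediate
17 | trans-fused 3,3-(ethylenedioxy)-4β-[2-(1,3-dioxolan-2-yl)ethyl]-5β,9α-dimethyl-10α-H-decalin-6,8-dione (drawn as the diketo tautomer) | C1COC2(O1)CC[C@H]3[C@@](C)(C(=O)CC(=O)[C@@H]3C)[C@@H]2CCC1OCCO1 | intermediate
18 | 9α-(2,5-dimethoxy-3-methylbenzyl)-3,3-(ethylenedioxy)-4β-[2-(1,3-dioxolan-2-yl)ethyl]-5β,9β-dimethyl-10α-H-decalin-6,8-dione | C1COC2(O1)CC[C@H]3[C@@](C)(C(=O)CC(=O)[C@]3(C)Cc3cc(OC)cc(C)c3OC)[C@@H]2CCC1OCCO1 | intermediate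
19 | 8-(trifluoromethanesulfonyloxy)-7-en-6-one derived from 18 | C1COC2(O1)CC[C@H]3[C@@](C)(C(=O)C=C(OS(=O)(=O)C(F)(F)F)[C@]3(C)Cc3cc(OC)cc(C)c3OC)[C@@H]2CCC1OCCO1 | intermediate
20 | 9α-(2,5-dimethoxy-3-methylbenzyl)-3,3-(ethylenedioxy)-4β-[2-(1,3-dioxolan-2-yl)ethyl]-5β,9β-dimethyl-10α-H-decal-7-en-6-one | C1COC2(O1)CC[C@H]3[C@@](C)(C(=O)C=C[C@]3(C)Cc3cc(OC)cc(C)c3OC)[C@@H]2CCC1OCCO1 | intermediate
21 | 9α-(2,5-dimethoxy-3-methylbenzyl)-3,3-(ethylenedioxy)-4β-[2-(1,3-dioxolan-2-yl)ethyl]-5β,8α,9β-trimethyl-10α-H-decalin-6-one | C1COC2(O1)CC[C@H]3[C@@](C)(C(=O)C[C@H](C)[C@]3(C)Cc3cc(OC)cc(C)c3OC)[C@@H]2CCC1OCCO1 | intermediate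
22 | 9α-(2,5-dimethoxy-3-methylbenzyl)-3,3-(ethylenedioxy)-4β-[2-(1,3-dioxolan-2-yl)ethyl]-5β,8α,9β-trimethyl-10α-H-decalin | C1COC2(O1)CC[C@H]3[C@@](C)(CC[C@H](C)[C@]3(C)Cc3cc(OC)cc(C)c3OC)[C@@H]2CCC1OCCO1 | intermediate
23 | 3-[9α-(2,5-dimethoxy-3-methylbenzyl)-5β,8α,9β-trimethyl-3-oxo-10α-H-decalin-4β-yl]propanal (keto aldehyde, not isolated) | O=C1CC[C@H]2[C@@](C)(CC[C@H](C)[C@]2(C)Cc2cc(OC)cc(C)c2OC)[C@@H]1CCC=O | intermediate
24 | 3-[9α-(2,5-dimethoxy-3-methylbenzyl)-5β,8α,9β-trimethyl-3-oxo-10α-H-decalin-4β-yl]propanoic acid | O=C1CC[C@H]2[C@@](C)(CC[C@H](C)[C@]2(C)Cc2cc(OC)cc(C)c2OC)[C@@H]1CCC(=O)O | intermediate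
25 | 3-[9α-(2,5-dimethoxy-3-methylbenzyl)-5β,8α,9β-trimethyl-3-(propan-2-ylidene)-10α-H-decalin-4β-yl]propanoic acid | CC(C)=C1CC[C@H]2[C@@](C)(CC[C@H](C)[C@]2(C)Cc2cc(OC)cc(C)c2OC)[C@@H]1CCC(=O)O | intermediate
26 | 3-{5β,8α,9β-trimethyl-9α-[(5-methyl-3,6-dioxocyclohexa-1,4-dien-1-yl)methyl]-3-(propan-2-ylidene)-10α-H-decalin-4β-yl}propanoic acid (quinone, not isolated) | CC(C)=C1CC[C@H]2[C@@](C)(CC[C@H](C)[C@]2(C)CC2=CC(=O)C=C(C)C2=O)[C@@H]1CCC(=O)O | intermediate
27 | 3-[9α-(2,5-dihydroxy-3-methylbenzyl)-5β,8α,9β-trimethyl-3-(propan-2-ylidene)-10α-H-decalin-4β-yl]propanoic acid (CNP0286368.1) | CC(C)=C1CC[C@H]2[C@@](C)(CC[C@H](C)[C@]2(C)Cc2cc(O)cc(C)c2O)[C@@H]1CCC(=O)O | target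

**Step count and risks**

Total step count: 20 (steps 1–4 for the arylmethyl bromide, steps 5–20 for the main line).
Longest linear sequence: 16 steps (steps 5–20, from 6).

Steps most likely to fail:

Step 12. What may go wrong: poor facial selectivity at C-10 in the ring-A Michael closure (leading to cis ring fusion), or stalling and reversal of the sequence before the Claisen closure under equilibrating alkoxide conditions. Fallback: setting out from 15, condensation with benzylamine (4 Å molecular sieves, toluene, 20 °C) would give the N-benzyl ketimine F1. On warming in THF its more substituted secondary-enamine tautomer should add to the enoate under neutral conditions through the compact, internally proton-transferring (aza-ene-type) transition state of imine Michael additions. Mild hydrolysis with aqueous acetic acid would then give the ring-A keto ester 16, this time isolated and freed from any C-10 epimer. Treatment with t-BuOK in THF would effect the Dieckmann-type closure and bring the material back to the route at 17.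

Step 13. What may go wrong: incomplete second deprotonation at the tertiary C-9–H and competing O-alkylation or C-7 alkylation of the mono-enolate. Fallback: setting out from 17, triflation (Tf2O, pyridine) at the C-8 oxygen, which is clearly the less hindered one while C-9 is still tertiary, would give the vinylogous triflate F2. Palladium-catalysed formate reduction (Pd(OAc)2, PPh3, HCO2H, n-Bu3N) would give the enone F3. LDA and Me3SiCl (γ-deprotonation at C-9, the only enolisable position) would give the 1-silyloxydiene F4. Its ZnBr2-mediated alkylation with the SN1-active benzylic bromide 5 at the γ-terminus (vinylogous Mukaiyama-type alkylation, anti to the C-5 methyl) would come back to the route at 20, which also bypasses steps 14 and 15.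

Step 19. What may go wrong: acetone self-coupling or arrest at the pinacol stage outrunning the mixed coupling at the hindered C-3 ketone, together with enolisation-induced epimerisation at C-4. Fallback: setting out from 24, addition of 2-lithio-2-(methylseleno)propane (from 2,2-bis(methylseleno)propane and n-BuLi, in excess to allow for the carboxylate) would give the β-hydroxy selenide F5; such selenium-stabilised carbanions are weakly basic and add to hindered, enolisable ketones. Reductive elimination with MsCl and Et3N (through the seleniranium ion) would then give the tetrasubstituted alkene and come back to the route at 25.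

Further compounds
F1 | step 12 | methyl (2E,7S,8S)-9-(benzylimino)-7-[2-(1,3-dioxolan-2-yl)ethyl]-6,6-(ethylenedioxy)-2,8-dimethyldec-2-enoate (N-benzyl ketimine of 15) | CC(=NCc1ccccc1)[C@@H](C)[C@H](CCC1OCCO1)C1(CC/C=C(\C)C(=O)OC)OCCO1
F2 | step 13 | 3,3-(ethylenedioxy)-4β-[2-(1,3-dioxolan-2-yl)ethyl]-5β,9α-dimethyl-8-(trifluoromethanesulfonyloxy)-10α-H-decal-7-en-6-one | C1COC2(O1)CC[C@H]3[C@@](C)(C(=O)C=C(OS(=O)(=O)C(F)(F)F)[C@@H]3C)[C@@H]2CCC1OCCO1
F3 | step 13 | 3,3-(ethylenedioxy)-4β-[2-(1,3-dioxolan-2-yl)ethyl]-5β,9α-dimethyl-10α-H-decal-7-en-6-one | C1COC2(O1)CC[C@H]3[C@@](C)(C(=O)C=C[C@@H]3C)[C@@H]2CCC1OCCO1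
F4 | step 13 | 3,3-(ethylenedioxy)-4β-[2-(1,3-dioxolan-2-yl)ethyl]-5β,9-dimethyl-6-(trimethylsilyloxy)-10α-H-decalin-6,8-diene (1-silyloxydiene) | C1COC2(O1)CC[C@H]3[C@@](C)(C(O[Si](C)(C)C)=CC=C3C)[C@@H]2CCC1OCCO1
F5 | step 19 | 3-{9α-(2,5-dimethoxy-3-methylbenzyl)-3-hydroxy-5β,8α,9β-trimethyl-3-[2-(methylseleno)propan-2-yl]-10α-H-decalin-4β-yl}propanoic acid (C-3 configuration unassigned) | C[Se]C(C)(C)C1(O)CC[C@H]2[C@@](C)(CC[C@H](C)[C@]2(C)Cc2cc(OC)cc(C)c2OC)[C@@H]1CCC(=O)O
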